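**Plan**

- Retrosynthesis: the C1 carbinol is inverted via its ketone and the orthocinnamate cage (C–O bonds to O4, O6, O15) is opened to a tetraol; C15 and the C4/C6 oxygens are then taken off back to a Δ5-octalin; finally ring B is cut at C7–C8 and C9–C10, which removes a bare C2 unit from a 1-alkenylcyclohexene.
- Enabling feature: C8–C9 of ring B is an unsubstituted ethano bridge between C7 and C10. C7–C6–C5–C10 can be written as an (E)-diene on ring A, and C10 is next to the carbinol C1, whose oxygen can carry the two carbons as a vinylsilane (temporary tether, removed afterwards).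
- Forward: ring A comes from 2-methylcyclohexane-1,3-dione (triflate, Suzuki coupling, CBS reduction); the silicon-tethered intramolecular Diels–Alder reaction closes ring B; silicon is removed; C6 then C4 are oxygenated, C15 is added, the orthoester closes the two remaining rings, and C1 is corrected last.
- Stereochemistry: C1 is set by CBS catalysis. C10 and C7 follow from the tether and the (E)-alkene in the cycloaddition. C6 comes from O1-directed epoxidation, C5 from O6-tethered hydrosilylation, and C4 from OsO4 attack anti to the angular methyl. The orthoester carbon is fixed by the cage, and C1 is finally set by hydride attack anti to the angular methyl.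

Key step: step 6

Remark: eudesmane numbering is used (ring A = C1–C5 and C10; ring B = C5–C10; C15 = carbon on C4). α/β are used in the steroid sense for the usual drawing (ring A left, β toward the viewer). In these terms the target has 1α-OH, 4β-O, 6β-O, 5β-H, 7β-isopropyl (axial) and 10α-methyl, with C15 on the α face. The SMILES strings are authoritative.

Step 1
Reactants: 1 2-methylcyclohexane-1,3-dione
Product: 2 2-methyl-3-oxocyclohex-1-en-1-yl trifluoromethanesulfonate
Conditions: Tf2O, pyridine, CH2Cl2, −78 to 0 °C
Reagents that add atoms: trifluoromethanesulfonic anhydride, O=S(=O)(OS(=O)(=O)C(F)(F)F)C(F)(F)F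
Why: O-sulfonylation of the enol of a symmetric cyclic 1,3-diketone (vinylogous acyl triflate formation), for which only one enol triflate is possible.

Step 2
Reactants: 3 3-methylbut-1-yne
Product: 4 (E)-4,4,5,5-tetramethyl-2-(3-methylbut-1-en-1-yl)-1,3,2-dioxaborolane
Conditions: pinacolborane, Cp2Zr(H)Cl (5 mol%), Et3N (10 mol%), neat, 60 °C, sealed
Reagents that add atoms: pinacolborane, B1OC(C)(C)C(C)(C)O1
Why: zirconium-catalysed syn hydroboration of a terminal alkyne, which places boron at the terminal carbon and should give the (E)-alkenylboronate.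

Step 3
Reactants: 2 enol triflate; 4 (E)-alkenylboronate
Product: 5 2-methyl-3-[(E)-3-methylbut-1-en-1-yl]cyclohex-2-en-1-one
Conditions: Pd(dppf)Cl2 (3 mol%), K3PO4, dioxane/H2O, 60 °C
Reagents that add atoms: none
Why: Suzuki–Miyaura coupling of a vinylogous acyl triflate with an alkenylboronate, which proceeds with retention of the (E) geometry that later defines C7.

Step 4
Reactants: 5 dienone
Product: 6 (R)-2-methyl-3-[(E)-3-methylbut-1-en-1-yl]cyclohex-2-en-1-ol
Conditions: (S)-Me-CBS oxazaborolidine (0.2 equiv), BH3·SMe2, toluene, −40 °C; then MeOH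
Reagents that add atoms: none
Why: Corey–Bakshi–Shibata 1,2-reduction in which the tetrasubstituted enone carbon acts as the large group, so the (S)-catalyst should deliver hydride to give the (R)-carbinol, the only stereocentre set by an external chiral source.

Step 5
Reactants: 6 (R)-dienol
Product: 7 dimethyl(vinyl)silyl ether of 6
Conditions: chloro(dimethyl)vinylsilane, imidazole, CH2Cl2, 0 °C
Reagents that add atoms: chloro(dimethyl)vinylsilane, C=C[Si](C)(C)Cl
Why: O-silylation of a secondary allylic alcohol, which installs the future C8–C9 unit as a vinylsilane on the C1 oxygen without touching the stereocentre.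

Step 6
Reactants: 7 dimethyl(vinyl)silyl ether
Product: 8 Diels–Alder adduct (O1β–SiMe2–C9β siloxane of 7β-isopropyl-10α-methyl-15-noreudesm-5-ene)
Conditions: toluene (0.01 M), BHT (cat.), base-washed sealed tube, 180–190 °C
Reagents that add atoms: none
Why: Thermal, concerted and suprafacial intramolecular Diels–Alder reaction of the semicyclic diene C10=C5–C6=C7 with the unactivated vinylsilane held on O1; the closest known type is the silicon-tethered Diels–Alder reaction of vinylsilyl ethers of dienols, used as a masked addition of ethylene. Ring B closes as the cyclohexene of the (4+2) event (bonds C7–C8 and C9–C10), and the 1-oxa-2-silacyclopentane closes with the same C9–C10 bond through the three-atom tether C1–O–Si (type 1 intramolecular mode), which also fixes which vinyl carbon meets C10. C10 is set because the short tether can reach only the diene face that carries O1, so C9 ends cis and the methyl trans to O1; C7 is set by the (E) geometry of C6=C7, the suprafacial addition placing H7 on the side of the C10 methyl and the isopropyl group on the opposite, axial-type side that is thermodynamically less favoured but cannot equilibrate because C7 never becomes enolisable. C9 is a stereocentre only while silicon is attached and is erased in step 7. The step needs periselectivity over the 1,5-hydrogen shift open to the inside methyl of the diene and over polymerisation, which the entropic gain of the tether, high dilution and a radical inhibitor should secure; regioselectivity is not an issue for a two-carbon unit without substituents.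

Step 7
Reactants: 8 siloxane adduct
Product: 9 7αH,10α-15-noreudesm-5-en-1β-ol
Conditions: Bu4NF (5 equiv), DMF (moist), 80 °C
Reagents that add atoms: none
Why: Fluoride-induced protodesilylation of a 1-oxa-2-silacyclopentane, in which fluoride opens the Si–O bond and the freed γ-alkoxide assists cleavage of the C9–Si bond through a pentacoordinate silicate, so that C9 becomes a plain CH2 and the C1 carbinol is released unchanged.

Step 8
Reactants: 9 octalinol
Product: 10 5β,6β-epoxy-7αH,10α-15-noreudesman-1β-ol
Conditions: VO(acac)2 (5 mol%), t-BuOOH (1.5 equiv), CH2Cl2, 0 °C to rt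
Reagents that add atoms: tert-butyl hydroperoxide, CC(C)(C)OO
Why: Hydroxyl-directed VO(acac)2/t-BuOOH epoxidation of a homoallylic alcohol, in which the vanadate ester of the axial 1β-oxygen can reach only the β face of C5=C6 and so sets the C6–O bond cis to the isopropyl group and trans to the angular methyl.

Step 9
Reactants: 10 epoxy alcohol
Product: 11 7αH,10α-15-noreudesm-4-ene-1β,6β-diol
Conditions: Et2Al(TMP) (from LiTMP and Et2AlCl, 4 equiv), toluene, 0 °C to rt
Reagents that add atoms: none
Why: Aluminium amide-mediated isomerisation of an epoxide to an allylic alcohol by syn β-elimination, in which the C5–O bond at the tertiary carbon breaks and the only available syn hydrogen (H4β) is removed, moving the double bond to C4=C5 and leaving the C6 carbinol as an allylic anchor.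

Step 10
Reactants: 11 allylic diol
Product: 14 5βH,7αH,10α-15-noreudesmane-1β,4β,6β-triol, via bis(dimethylsilyl) ether 12 (not isolated), via oxasilolane 13 (not isolated)
Conditions: (HMe2Si)2NH, neat, 60 °C; then Pt2(dvds)3 (0.5 mol%, dvds = (CH2=CHSiMe2)2O), toluene, 60 °C; then KF, KHCO3, 30% H2O2, THF/MeOH, 40 °C
Reagents that add atoms: hydrogen peroxide, OO
Why: Platinum-catalysed intramolecular hydrosilylation of an allylic hydrosilyl ether (5-endo) followed by Tamao–Fleming oxidation, in which the silicon on O6 can reach only C4 and only on the face of O6, so hydrogen adds syn to C5 on the β face (trans ring fusion, a kinetic result) and oxidation with retention gives the 4β-carbinol, while the silyl ether on O1 would have to form a quaternary C5–Si bond and should stay a spectator.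

Step 11
Reactants: 14 triol
Product: 15 1β,6β-dihydroxy-5βH,7αH,10α-15-noreudesman-4-one
Conditions: TEMPO (10 mol%), KBr (10 mol%), NaOCl (1.05 equiv), NaHCO3, CH2Cl2/H2O, 0 °C
Reagents that add atoms: none
Why: Anelli (oxoammonium) oxidation, which is sensitive to steric hindrance, so the equatorial C4 carbinol with one methylene neighbour should react ahead of the axial neopentyl C1 carbinol and of the C6 carbinol next to the axial isopropyl group, and the cold buffered medium should leave the epimerisable C5 centre alone.

Step 12
Reactants: 15 hydroxy ketone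
Product: 16 5βH,7αH,10α-eudesm-4(15)-ene-1β,6β-diol
Conditions: Zn, CH2Br2, TiCl4, THF/CH2Cl2, 0 °C to rt
Reagents that add atoms: dibromomethane, BrCBr
Why: Takai–Lombardo methylenation, a non-basic carbonyl olefination chosen because the β-hydroxy ketone would risk retro-aldol cleavage, elimination or C5 epimerisation under Wittig conditions.

Step 13
Reactants: 16 methylene diol
Product: 17 5βH,7αH,10α-eudesmane-1β,4β,6β,15-tetraol
Conditions: OsO4 (2 mol%), NMO, acetone/H2O, rt
Reagents that add atoms: N-methylmorpholine N-oxide, C[N+]1([O-])CCOCC1; water, O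
Why: Upjohn dihydroxylation of the exocyclic alkene, for which the α face of C4 in the locked trans-decalin is screened by the 1,3-diaxial C10 methyl, so OsO4 should add from the β face and give the equatorial 4β-hydroxyl with C15 axial (α).

Step 14
Reactants: 18 (E)-cinnamonitrile
Product: 20 trimethyl (E)-orthocinnamate, via imidate hydrochloride 19 (not isolated)
Conditions: HCl (g), MeOH (1.1 equiv), Et2O, 0 °C; then MeOH, rt
Reagents that add atoms: methanol, CO
Why: Pinner reaction, in which HCl-mediated addition of methanol to the nitrile gives the imidate hydrochloride and its methanolysis gives the orthoester, the (E)-alkene not being involved.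

Step 15
Reactants: 17 tetraol; 20 trimethyl (E)-orthocinnamate
Product: 21 4β,6β,15-orthocinnamate of 17 (free 1β-OH; C1 epimer of the target)
Conditions: CSA (5 mol%), 4 Å MS, CH2Cl2, rt; then Et3N
Reagents that add atoms: none
Why: Acid-catalysed transorthoesterification, in which the rigid 1,2,4-triol array O15/O4/O6 closes the 2,7,8-trioxabicyclo[3.2.1]octane under thermodynamic control, the distant axial 1β-hydroxyl cannot form a cage and stays free, and the orthoester carbon takes the only configuration the cage allows.

Step 16
Reactants: 21 orthoester alcohol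
Product: 22 1-oxo orthoester (4β,6β,15-orthocinnamate of the 1-ketone)
Conditions: Dess–Martin periodinane, NaHCO3, CH2Cl2, 0 °C to rt
Reagents that add atoms: none
Why: Dess–Martin oxidation of the single free secondary alcohol under bicarbonate buffer, which protects the acid-labile orthoester.

Step 17
Reactants: 22 orthoester ketone
Product: 23 target CNP0190302.1
Conditions: NaBH4, MeOH/THF, −20 °C
Reagents that add atoms: none
Why: Hydride reduction of a cyclohexanone next to a quaternary centre, in which NaBH4 should attack C1 axially from the β face, anti to the axial 10α-methyl, and give the equatorial 1α-alcohol cis to that methyl, the orthoester and styryl group being inert.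

**Compound list**

1 | 2-methylcyclohexane-1,3-dione | CC1C(=O)CCCC1=O | starting material
2 | 2-methyl-3-oxocyclohex-1-en-1-yl trifluoromethanesulfonate | CC1=C(OS(=O)(=O)C(F)(F)F)CCCC1=O | intermediate
3 | 3-methylbut-1-yne | CC(C)C#C | starting material
4 | (E)-4,4,5,5-tetramethyl-2-(3-methylbut-1-en-1-yl)-1,3,2-dioxaborolane | CC(C)/C=C/B1OC(C)(C)C(C)(C)O1 | intermediate
5 | 2-methyl-3-[(E)-3-methylbut-1-en-1-yl]cyclohex-2-en-1-one | CC(C)/C=C/C1=C(C)C(=O)CCC1 | intermediate
6 | (R)-2-methyl-3-[(E)-3-methylbut-1-en-1-yl]cyclohex-2-en-1-ol | CC(C)/C=C/C1=C(C)[C@H](O)CCC1 | intermediate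
7 | dimethyl(vinyl)silyl ether of 6 | CC(C)/C=C/C1=C(C)[C@H](O[Si](C)(C)C=C)CCC1 | intermediate
8 | Diels–Alder adduct: 7β-isopropyl-10α-methyl-15-noreudesm-5-ene bridged O1β–SiMe2–C9β | CC(C)[C@@H]1C[C@@H]2[Si](C)(C)O[C@@H]3CCCC(=C1)[C@]23C | intermediate
9 | 7αH,10α-15-noreudesm-5-en-1β-ol | CC(C)[C@@H]1CC[C@@]2(C)C(=C1)CCC[C@H]2O | intermediate
10 | 5β,6β-epoxy-7αH,10α-15-noreudesman-1β-ol | CC(C)[C@@H]1CC[C@@]2(C)[C@]3(CCC[C@H]2O)O[C@H]13 | intermediate
11 | 7αH,10α-15-noreudesm-4-ene-1β,6β-diol | CC(C)[C@@H]1CC[C@@]2(C)C(=CCC[C@H]2O)[C@@H]1O | intermediate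
12 | 1,6-bis-O-(dimethylsilyl) ether of 11 | CC(C)[C@@H]1CC[C@@]2(C)C(=CCC[C@H]2O[SiH](C)C)[C@@H]1O[SiH](C)C | intermediate
13 | oxasilolane O6–SiMe2–C4β (5β-H) carrying the 1-O-dimethylsilyl ether | CC(C)[C@@H]1CC[C@@]2(C)[C@@H]3[C@@H]1O[Si](C)(C)[C@H]3CC[C@H]2O[SiH](C)C | intermediate
14 | 5βH,7αH,10α-15-noreudesmane-1β,4β,6β-triol | CC(C)[C@@H]1CC[C@@]2(C)[C@H]([C@@H]1O)[C@@H](O)CC[C@H]2O | intermediate
15 | 1β,6β-dihydroxy-5βH,7αH,10α-15-noreudesman-4-one | CC(C)[C@@H]1CC[C@@]2(C)[C@H]([C@@H]1O)C(=O)CC[C@H]2O | intermediate
16 | 5βH,7αH,10α-eudesm-4(15)-ene-1β,6β-diol | CC(C)[C@@H]1CC[C@@]2(C)[C@H]([C@@H]1O)C(=C)CC[C@H]2O | intermediate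
17 | 5βH,7αH,10α-eudesmane-1β,4β,6β,15-tetraol | CC(C)[C@@H]1CC[C@@]2(C)[C@H]([C@@H]1O)[C@](O)(CO)CC[C@H]2O | intermediate
18 | (E)-cinnamonitrile | N#C/C=C/c1ccccc1 | starting material
19 | methyl (E)-cinnamimidate hydrochloride | COC(=[NH2+])/C=C/c1ccccc1.[Cl-] | intermediate
20 | trimethyl (E)-orthocinnamate | COC(OC)(OC)/C=C/c1ccccc1 | intermediate
21 | 4β,6β,15-orthocinnamate of 17 with free 1β-OH | CC(C)[C@@H]1CC[C@@]2(C)[C@@H]3[C@@H]1O[C@]1(/C=C/c4ccccc4)OC[C@@]3(CC[C@H]2O)O1 | intermediate
22 | 1-oxo orthoester | CC(C)[C@@H]1CC[C@@]2(C)[C@@H]3[C@@H]1O[C@]1(/C=C/c4ccccc4)OC[C@@]3(CCC2=O)O1 | intermediate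
23 | CNP0190302.1 | CC(C)[C@@H]1CC[C@@]2(C)[C@@H]3[C@@H]1O[C@]1(/C=C/c4ccccc4)OC[C@@]3(CC[C@@H]2O)O1 | target

Total steps: 17. Longest linear sequence: 15 (steps 1, 3–13, 15–17).

**Steps most likely to fail**

Step 6. The closure may be overtaken by the 1,5-hydrogen shift of the inside C10 methyl, or stall because the diene is hindered and the dienophile unactivated. Fallback, from 6 back to 9: the tether atom is changed from silicon to magnesium. Dienol 6 is treated with CH2=CHMgBr (2.2 equiv, THF, 0 °C); the first equivalent deprotonates and the second gives, by ligand exchange, the alkoxy(vinyl)magnesium F1. The solvent is exchanged for toluene and the mixture is heated (about 110–130 °C, sealed), so that the metal-tethered (4+2) closure gives the 1-oxa-2-magnesacyclopentane F2. Its C–Mg and O–Mg bonds are protonated on aqueous NH4Cl work-up to give 9 directly. This temporary magnesium connection is a known variant of the tethered ethylene Diels–Alder reaction; it should run at lower temperature and by-passes steps 5 and 7, so it also answers a sluggish protodesilylation.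

Step 11. Site selection among three secondary carbinols may be poor, with over-oxidation at C1 or C6. Fallback, from 14 back to 22: the oxygens are told apart by protection instead of by rate. Triol 14 and 4-methoxybenzaldehyde dimethyl acetal (CSA, CH2Cl2) should give the 4,6-O-(4-methoxybenzylidene) acetal F3 of the syn-1,3-diol. Reductive opening with iBu2AlH (CH2Cl2, −78 to 0 °C), which coordinates the less hindered O4, should leave the 6-O-(4-methoxybenzyl) ether F4 with free C1 and C4 hydroxyls. Dess–Martin oxidation of both gives the 1,4-diketone F5. Takai–Lombardo methylenation at the less hindered C4 carbonyl (C1 is flanked by the quaternary C10) gives the methylene ketone F6. OsO4/NMO gives the 4β,15-diol F7, and DDQ (CH2Cl2/H2O) removes the ether to give the triol ketone F8. Transorthoesterification of F8 with 20 (CSA, 4 Å MS) then gives 22, so step 16 is no longer needed.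

Step 15. Cage closure may be incomplete, stopping at monocyclic mixed orthoesters, or the product may be lost to acid during exchange. Fallback, from 17 back to 21: the acyl carbon is introduced at the ester level. The primary C15 hydroxyl of 17 is acylated with cinnamoyl chloride (2,4,6-collidine, CH2Cl2, −40 °C) to give the 15-O-cinnamate F9. Acid-catalysed intramolecular orthoesterification (CSA, benzene, 4 Å MS, 60 °C, removal of water) lets the neighbouring 4β- and 6β-hydroxyls add to the ester carbonyl and close the cage to 21.

Further compounds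
F1 | step 6 | [(R)-2-methyl-3-((E)-3-methylbut-1-en-1-yl)cyclohex-2-en-1-yl]oxy(vinyl)magnesium | CC(C)/C=C/C1=C(C)[C@H](O[Mg]C=C)CCC1
F2 | step 6 | magnesium analogue of 8 (O1β–Mg–C9β 1-oxa-2-magnesacyclopentane) | CC(C)[C@@H]1C[C@@H]2[Mg]O[C@@H]3CCCC(=C1)[C@]23C
F3 | step 11 | 4,6-O-(4-methoxybenzylidene) acetal of 14 | CC(C)[C@@H]1CC[C@@]2(C)[C@@H]3[C@@H]1O[C@@H](c1ccc(OC)cc1)O[C@H]3CC[C@H]2O
F4 | step 11 | 6-O-(4-methoxybenzyl) ether of 14 | CC(C)[C@@H]1CC[C@@]2(C)[C@H]([C@@H]1OCc1ccc(OC)cc1)[C@@H](O)CC[C@H]2O
F5 | step 11 | 6β-(4-methoxybenzyloxy)-5βH,7αH,10α-15-noreudesmane-1,4-dione | CC(C)[C@@H]1CC[C@@]2(C)[C@H]([C@@H]1OCc1ccc(OC)cc1)C(=O)CCC2=O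
F6 | step 11 | 6β-(4-methoxybenzyloxy)-5βH,7αH,10α-eudesm-4(15)-en-1-one | CC(C)[C@@H]1CC[C@@]2(C)[C@H]([C@@H]1OCc1ccc(OC)cc1)C(=C)CCC2=O
F7 | step 11 | 4β,15-dihydroxy-6β-(4-methoxybenzyloxy)-5βH,7αH,10α-eudesman-1-one | CC(C)[C@@H]1CC[C@@]2(C)[C@H]([C@@H]1OCc1ccc(OC)cc1)[C@](O)(CO)CCC2=O
F8 | step 11 | 4β,6β,15-trihydroxy-5βH,7αH,10α-eudesman-1-one | CC(C)[C@@H]1CC[C@@]2(C)[C@H]([C@@H]1O)[C@](O)(CO)CCC2=O
F9 | step 15 | 15-O-(E)-cinnamate of 17 | CC(C)[C@@H]1CC[C@@]2(C)[C@H]([C@@H]1O)[C@](O)(COC(=O)/C=C/c1ccccc1)CC[C@H]2O
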